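# Proposed synthesis of (2R)-2-[8-hydroxy-2,2-dimethyl-7-(3-methylbut-2-en-1-yl)-2H-chromen-6-yl]chroman-7-ol by a three-component conjunctive coupling

Atom labels follow flavan numbering: O1, C2, C3, C4, C4a, C5–C8, C8a for rings C and A, and C1'–C6' for ring B. The dimethylpyran fused to C4'–C5' is called ring D. In chromene-based names of ring B fragments, chromene C6 is C1', C7 is C2' and C8 is C3'.

## Analysis of the target

The target is a flavan: a chromane (benzo ring A fused to the oxygen heterocycle ring C) carrying ring B at C2. Ring B is substituted everywhere except C6': C2' bears a 3-methylbut-2-enyl (prenyl) group, C3' a free hydroxyl, and C4'–C5' are fused through O4' to a 2,2-dimethyl-2H-pyran (ring D); ring A has one free hydroxyl at C7. There is a single stereocentre, C2, of R configuration (O1 > C1' > C3 > H), so only absolute control is needed. C2 is a benzylic ether carbon whose aryl group has an oxygen (O4') para to it, so the C2–O1 bond can ionise under acid and the configuration can be lost. The prenyl group sits next to a free phenol and can close onto it under acid, and the two alkenes (prenyl and ring D) exclude hydrogenolysis and electrophilic oxidants. The difficulty is to set an isolated benzylic stereocentre that has no neighbouring group to direct it, next to a crowded C1' flanked by the prenyl group, and to finish without strong acid or hydrogenation. The strategy rests on the two-carbon unit C2–C3: C2 holds ring B and a heteroatom, and C3 is a methylene bonded to the benzylic C4 of ring A. A vinylboron unit maps onto this pair, with boron standing in for O1, ring B arriving at C2 by migration from boron and the ring A benzyl carbon arriving at C3; O1–C8a is then the only skeletal bond left to make.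

## Retrosynthetic reasoning

**21 to 20.** The two phenols are unmasked last. Methoxymethyl ethers are chosen because the oxygens must pass through an aryllithium, a borate, zerovalent nickel, alkaline peroxide and a hot carbonate base, none of which attacks an acetal. Benzyl ethers are excluded by the two alkenes. The forward step must cleave two aryl acetals without protonating either alkene and without ionising C2–O1.

**20 to 19.** Ring C is opened at O1–C8a, the aryl ether bond, giving the (R)-1,3-diarylpropan-1-ol 19 with a chlorine on C8a. This bond is cut in preference to O1–C2 because closing it forwards makes no bond at the stereocentre, so the configuration of 19 passes unchanged into 20. Closure at C2 would be a displacement at an easily ionised benzylic carbon. Chlorine is the halogen because it must survive the nickel step earlier in the route.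

**19 to 18.** The C2–O bond is traced back to a C2–B bond. Oxidation of a secondary boronic ester goes with retention, so the configuration of the alcohol is that of boronate 18, which brings the target into the reach of boron chemistry.

**18 to 10, 15 and 14.** Two bonds are cut at once, C2–C1' and C3–C4. The three pieces are vinylboronate 15 (C2 and C3), the ring B bromide 10 (lithiated to 16 and bound to boron as ate complex 17) and the ring A benzyl bromide 14. Both rings are then complete before they are joined, no redox adjustment of the three-carbon chain is needed, and the stereocentre forms in the same step as the skeleton. The forward reaction must make the aryl shift and the C3–C4 coupling happen on a chiral nickel centre, faster than any uncatalysed alkylation of 17.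

**10 to 9, 8, 5 and 7.** The acetal of 10 comes from phenol 9. The prenyl group of 9 is traced to the oxygen of 5 through the tertiary allyl ether 8: a [3,3] shift can deliver the allyl unit only to C7, the one ortho carbon bearing hydrogen, and it turns the 1,1-dimethylallyl ether into the linear prenyl group. This fixes the regiochemistry on a ring where direct C-alkylation would not be selective. Ether 8 comes from 5 and the allylic carbonate 7, which is made from alcohol 6.

**5 to 4, 3, 1 and 2.** Ring D is traced to the propargyl ether 3 through a second sigmatropic sequence. In 1 the methoxy group blocks one ortho position, so the pyran can close only on the other. The methyl group also tells the two oxygens apart, and the bromine is para to the ether oxygen from the start, which is the position that becomes C1'. Demethylation of 4 gives 5.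

**14 to 13, 12 and 11.** The benzyl bromide comes from aldehyde 11, which already has the chlorine ortho and the oxygen para to the one-carbon substituent. Protection, reduction and bromination complete it.

## Alternatives that were turned down

**Alternative 1: enantioconvergent closure of ring C through a para-quinone methide of ring B.** The disconnection is O1–C2. The precursor is the racemic benzylic alcohol A2, 1-[3,4-dihydroxy-2-(3-methylbut-2-en-1-yl)phenyl]-3-[2-hydroxy-4-(tert-butyldimethylsilyloxy)phenyl]propan-1-ol. A chiral phosphoric acid would ionise A2 to the para-quinone methide and guide the ring A phenol oxygen onto C2 (6-exo), giving the (R)-flavan catechol A1 from both enantiomers of A2.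
- For: A2 needs no asymmetric step, the catalysis is metal-free, and acid-catalysed additions to quinone methides formed in the flask are a well-developed reaction type. On the precedent for its stereo-determining step this alternative is stronger than the chosen route.
- Against: the quinone methide needs a free 4'-OH, so ring D cannot be in place. It would have to be built on A1 afterwards, by telling apart the 3'- and 4'-hydroxyls and then a propargyl ether rearrangement at high temperature. During that sequence the C2–O1 bond of a 4'-hydroxyflavan can reopen to the same quinone methide, now without the catalyst, and the configuration can erode. The ortho prenyl group also twists the methide out of plane and slows its formation.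
- Comparison: several steps follow the stereocentre here, one of them hot. The chosen route finishes ring B first and follows the stereocentre with only three mild steps.

**Alternative 2: ring C closed by intramolecular aryl ether formation from a bromo alcohol.** The disconnection is O1–C8a. The (R)-alcohol A4, (1R)-3-[2-bromo-4-(methoxymethoxy)phenyl]-1-[8-(methoxymethoxy)-2,2-dimethyl-7-(3-methylbut-2-en-1-yl)-2H-chromen-6-yl]propan-1-ol, would cyclise under palladium catalysis with a bulky biaryl di-tert-butylphosphine and a carbonate base to A3, the bis(methoxymethyl) ether of the target, identical with 20.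
- For: every step is known chemistry, the bromide inserts more easily than the chloride of 19, and C2 is retained. On reliability this alternative is stronger.
- Against: the alternative only names the ring closure. A4 still has to be assembled, most plausibly through a ring B aryl ketone, a carbon–carbon bond formation to the ring A unit and an asymmetric ketone reduction. That is several steps for what the conjunctive coupling does in one, and the aryl bromide could not be carried through an organolithium step.
- Comparison: the chosen route uses the same closure (step 13) and keeps this ketone-based chemistry as its fallback. What it adds is that the two skeletal bonds and the stereocentre form together from three finished fragments.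

**Alternative 3: hetero-Diels–Alder reaction of an ortho-quinone methide with a ring B styrene.** The disconnections are O1–C2 and C3–C4. A chiral Brønsted acid would dehydrate the hydroxybenzyl alcohol A6, 5-(tert-butyldimethylsilyloxy)-2-(hydroxymethyl)phenol, to the ortho-quinone methide. This would add across the vinyl group of styrene A7, 8-(tert-butyldimethylsilyloxy)-6-ethenyl-2,2-dimethyl-7-(3-methylbut-2-en-1-yl)-2H-chromene, to give A5, the bis(silyl) ether of the target.
- For: this is the shortest route. Ring C, two bonds and the stereocentre form in one step, and the polarity of the partners gives the 2-aryl regiochemistry. On step economy it is stronger than the chosen route.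
- Against: enantiocontrol by a chiral acid usually relies on a quinone methide stabilised by an aryl group on the methide carbon and on a dienophile that can hydrogen-bond to the catalyst. Here the methide carbon is an unsubstituted CH2 and A7 has no such handle. A7 also offers three electron-rich alkenes, and the prenyl and ring D double bonds are competent dienophiles for the same heterodiene. The acid would also endanger the silyl ethers and ring D.
- Comparison: chemoselectivity and enantioselectivity are both open here. In the chosen route the vinyl group is the only alkene bound to boron, so it is the only one that can take part, and the stereocentre is set on a metal with a defined chiral ligand.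

Key step: step 11

Assumption: the sense of induction of the diamine in step 11 cannot be derived with confidence. The (1S,2S) ligand is written; if a first run shows the opposite sense, its commercially available mirror image is used with nothing else changed.

## Route

Step 1
Reactants: 1 4-bromo-2-methoxyphenol; 2 3-chloro-3-methylbut-1-yne
Product: 3 4-bromo-2-methoxy-1-[(2-methylbut-3-yn-2-yl)oxy]benzene
Conditions: CuCl2·2H2O (1 mol%), DBU, MeCN, 0 °C → rt
Reagents that add atoms: none
Why: Copper-catalysed propargylic substitution of a tertiary propargyl chloride by a phenoxide is a standard route to aryl 1,1-dimethylpropargyl ethers and tolerates an ortho substituent; the aryl bromide is inert.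

Step 2
Reactants: 3 4-bromo-2-methoxy-1-[(2-methylbut-3-yn-2-yl)oxy]benzene
Product: 4 6-bromo-8-methoxy-2,2-dimethyl-2H-chromene
Conditions: PhNEt2, 180 °C
Reagents that add atoms: none
Why: Aromatic propargyl Claisen rearrangement: a [3,3] shift to the only free ortho carbon (the other carries OMe), enolisation, 1,5-hydrogen shift and 6π-electrocyclisation close the 2,2-dimethyl-2H-pyran ring.

Step 3
Reactants: 4 6-bromo-8-methoxy-2,2-dimethyl-2H-chromene
Product: 5 6-bromo-2,2-dimethyl-2H-chromen-8-ol
Conditions: NaSEt, DMF, 120 °C; then cold 1 M HCl
Reagents that add atoms: none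
Why: SN2 demethylation of the aryl methyl ether by thiolate. A basic method is chosen because the allylic ether of the chromene would not tolerate a boron or aluminium halide, and an electron-rich aryl bromide is not displaced by thiolate.

Step 4
Reactants: 6 2-methylbut-3-en-2-ol
Product: 7 tert-butyl 2-methylbut-3-en-2-yl carbonate
Conditions: n-BuLi, THF, −78 °C; Boc2O, −78 °C → rt
Reagents that add atoms: di-tert-butyl dicarbonate, CC(C)(C)OC(=O)OC(=O)OC(C)(C)C
Why: O-acylation of the tertiary lithium alkoxide by the dicarbonate gives the mixed allylic carbonate.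

Step 5
Reactants: 5 6-bromo-2,2-dimethyl-2H-chromen-8-ol; 7 tert-butyl 2-methylbut-3-en-2-yl carbonate
Product: 8 6-bromo-2,2-dimethyl-8-[(2-methylbut-3-en-2-yl)oxy]-2H-chromene
Conditions: Pd(PPh3)4 (2 mol%), THF, 0 °C → rt
Reagents that add atoms: none
Why: Tsuji–Trost O-allylation: the carbonate ionises to a 1,1-dimethylallylpalladium cation, and the tert-butoxide released on loss of carbon dioxide deprotonates the phenol; the phenoxide attacks the more substituted terminus under kinetic control to give the tertiary ether. Ionisation of an allylic carbonate at 0 °C is much faster than insertion of zerovalent palladium into an electron-rich aryl bromide.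

Step 6
Reactants: 8 6-bromo-2,2-dimethyl-8-[(2-methylbut-3-en-2-yl)oxy]-2H-chromene
Product: 9 6-bromo-2,2-dimethyl-7-(3-methylbut-2-en-1-yl)-2H-chromen-8-ol
Conditions: PhNEt2, 130 °C
Reagents that add atoms: none
Why: Aromatic Claisen rearrangement: the [3,3] shift delivers the allyl unit with transposition to C7, the only ortho carbon bearing hydrogen, so the 1,1-dimethylallyl ether becomes the linear prenyl group. The basic solvent suppresses acid-catalysed cleavage of the tertiary ether.

Step 7
Reactants: 9 6-bromo-2,2-dimethyl-7-(3-methylbut-2-en-1-yl)-2H-chromen-8-ol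
Product: 10 6-bromo-8-(methoxymethoxy)-2,2-dimethyl-7-(3-methylbut-2-en-1-yl)-2H-chromene
Conditions: NaH, THF/DMF, 0 °C; MOMCl, 0 °C → rt
Reagents that add atoms: chloromethyl methyl ether, COCCl
Why: O-alkylation of the sodium phenoxide; the strong base is used because the phenol is flanked on both sides.

Step 8
Reactants: 11 2-chloro-4-hydroxybenzaldehyde
Product: 12 2-chloro-4-(methoxymethoxy)benzaldehyde
Conditions: MOMCl, i-Pr2NEt, CH2Cl2, 0 °C → rt
Reagents that add atoms: chloromethyl methyl ether, COCCl
Why: The phenol para to the formyl group is acidic and is alkylated cleanly with an amine base.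

Step 9
Reactants: 12 2-chloro-4-(methoxymethoxy)benzaldehyde
Product: 13 [2-chloro-4-(methoxymethoxy)phenyl]methanol
Conditions: NaBH4, MeOH, 0 °C
Reagents that add atoms: none
Why: Borohydride reduction of an aryl aldehyde; the acetal and the aryl chloride are untouched.

Step 10
Reactants: 13 [2-chloro-4-(methoxymethoxy)phenyl]methanol
Product: 14 1-(bromomethyl)-2-chloro-4-(methoxymethoxy)benzene
Conditions: CBr4, PPh3, CH2Cl2, 0 °C
Reagents that add atoms: carbon tetrabromide, BrC(Br)(Br)Br
Why: Appel reaction under neutral conditions, which spares the acetal; the activated benzyl bromide is used soon after it is made.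

Step 11
Reactants: 10 6-bromo-8-(methoxymethoxy)-2,2-dimethyl-7-(3-methylbut-2-en-1-yl)-2H-chromene; 15 vinylboronic acid pinacol ester (2-ethenyl-4,4,5,5-tetramethyl-1,3,2-dioxaborolane); 14 1-(bromomethyl)-2-chloro-4-(methoxymethoxy)benzene
Product: 18 2-[(1R)-3-[2-chloro-4-(methoxymethoxy)phenyl]-1-[8-(methoxymethoxy)-2,2-dimethyl-7-(3-methylbut-2-en-1-yl)-2H-chromen-6-yl]propyl]-4,4,5,5-tetramethyl-1,3,2-dioxaborolane, via ring B aryllithium 16 (not isolated), via lithium aryl(vinyl)pinacolatoborate 17 (not isolated)
Conditions: t-BuLi (2 equiv), Et2O, −78 °C; 15, −78 → 0 °C; then Ni(cod)2 (10 mol%), (1S,2S)-N,N'-dimethyl-1,2-diphenylethane-1,2-diamine (12 mol%), 14 (slow addition), THF, 0 °C → rt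
Reagents that add atoms: none
Why: Proposed new method: bromine–lithium exchange on 10 gives aryllithium 16, which adds to boron of 15 to form the tetracoordinate ate complex 17; benzyl bromide 14 adds oxidatively to zerovalent nickel carrying the diamine, the benzylnickel bromide (divalent nickel) binds the vinyl group of 17, ring B migrates from boron to the α-carbon (C2) anti to the metal while the β-carbon (C3) bonds to nickel, and reductive elimination joins C3 to the benzylic carbon C4 and returns zerovalent nickel. The closest known reaction type is the nickel- or palladium-catalysed enantioselective conjunctive cross-coupling of vinylboron ate complexes with aryl or alkenyl triflates and with alkyl halides; a benzylic halide has not been shown as the electrophile. No ring is closed; the two skeletal bonds C2–C1' and C3–C4 are formed. The one new stereocentre, C2, is controlled by the chiral diamine on nickel, which fixes the alkene face that the metal occupies and so, through the anti-periplanar shift, the face that receives ring B. The step needs the nickel-bound pathway to outrun direct alkylation of 17 and addition of a free benzyl radical, insertion into the benzylic C–Br bond and not the aryl C–Cl bond, and reductive elimination ahead of β-hydride elimination from the alkylnickel. The substrate helps: the electron-rich ring B migrates readily, the benzylic C–Br bond is far weaker than the aryl C–Cl bond, the benzyl group has no β-hydrogen, a benzyl radical is nucleophilic and adds poorly to an electron-rich vinyl borate, and slow addition keeps the concentration of 14 low.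

Step 12
Reactants: 18 2-[(1R)-3-[2-chloro-4-(methoxymethoxy)phenyl]-1-[8-(methoxymethoxy)-2,2-dimethyl-7-(3-methylbut-2-en-1-yl)-2H-chromen-6-yl]propyl]-4,4,5,5-tetramethyl-1,3,2-dioxaborolane
Product: 19 (1R)-3-[2-chloro-4-(methoxymethoxy)phenyl]-1-[8-(methoxymethoxy)-2,2-dimethyl-7-(3-methylbut-2-en-1-yl)-2H-chromen-6-yl]propan-1-ol
Conditions: H2O2 (30% aq.), NaOH (3 M aq.), THF, 0 °C → rt
Reagents that add atoms: hydrogen peroxide, OO
Why: Oxidation of the boronic ester: hydroperoxide adds to boron and the carbon migrates to oxygen with retention, so the R boronate gives the R alcohol. Alkaline peroxide does not epoxidise the electron-rich alkenes.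

Step 13
Reactants: 19 (1R)-3-[2-chloro-4-(methoxymethoxy)phenyl]-1-[8-(methoxymethoxy)-2,2-dimethyl-7-(3-methylbut-2-en-1-yl)-2H-chromen-6-yl]propan-1-ol
Product: 20 (2R)-7-(methoxymethoxy)-2-[8-(methoxymethoxy)-2,2-dimethyl-7-(3-methylbut-2-en-1-yl)-2H-chromen-6-yl]-3,4-dihydro-2H-chromene
Conditions: Pd(OAc)2 (5 mol%), 2-(di-tert-butylphosphino)-2',4',6'-triisopropylbiphenyl (7.5 mol%), Cs2CO3, toluene, 90 °C
Reagents that add atoms: none
Why: Palladium-catalysed intramolecular C–O coupling: zerovalent palladium inserts into the aryl C–Cl bond, the palladium alkoxide forms, and C–O reductive elimination closes the six-membered ring C at O1–C8a. The bulky biaryl di-tert-butylphosphine makes reductive elimination faster than β-hydride elimination; no bond to C2 is made or broken, so the R configuration is carried through.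

Step 14
Reactants: 20 (2R)-7-(methoxymethoxy)-2-[8-(methoxymethoxy)-2,2-dimethyl-7-(3-methylbut-2-en-1-yl)-2H-chromen-6-yl]-3,4-dihydro-2H-chromene
Product: 21 (2R)-2-[8-hydroxy-2,2-dimethyl-7-(3-methylbut-2-en-1-yl)-2H-chromen-6-yl]-3,4-dihydro-2H-chromen-7-ol
Conditions: HCl (1.25 M in MeOH), THF, 0 °C → rt
Reagents that add atoms: none
Why: Acid-catalysed transacetalisation of the two aryl methoxymethyl ethers to dimethoxymethane. Dilute anhydrous acid near room temperature should be too mild to cyclise the prenyl group onto the 8-hydroxyl, to hydrate ring D or to ionise C2–O1, so C2 should remain R.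

## Compound list

1 | 4-bromo-2-methoxyphenol | COc1cc(Br)ccc1O | starting material
2 | 3-chloro-3-methylbut-1-yne | C#CC(C)(C)Cl | starting material
3 | 4-bromo-2-methoxy-1-[(2-methylbut-3-yn-2-yl)oxy]benzene | COc1cc(Br)ccc1OC(C)(C)C#C | intermediate
4 | 6-bromo-8-methoxy-2,2-dimethyl-2H-chromene | COc1cc(Br)cc2c1OC(C)(C)C=C2 | intermediate
5 | 6-bromo-2,2-dimethyl-2H-chromen-8-ol | Oc1cc(Br)cc2c1OC(C)(C)C=C2 | intermediate
6 | 2-methylbut-3-en-2-ol | C=CC(C)(C)O | starting material
7 | tert-butyl 2-methylbut-3-en-2-yl carbonate | C=CC(C)(C)OC(=O)OC(C)(C)C | intermediate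
8 | 6-bromo-2,2-dimethyl-8-[(2-methylbut-3-en-2-yl)oxy]-2H-chromene | C=CC(C)(C)Oc1cc(Br)cc2c1OC(C)(C)C=C2 | intermediate
9 | 6-bromo-2,2-dimethyl-7-(3-methylbut-2-en-1-yl)-2H-chromen-8-ol | CC(C)=CCc1c(Br)cc2c(c1O)OC(C)(C)C=C2 | intermediate
10 | 6-bromo-8-(methoxymethoxy)-2,2-dimethyl-7-(3-methylbut-2-en-1-yl)-2H-chromene | CC(C)=CCc1c(Br)cc2c(c1OCOC)OC(C)(C)C=C2 | intermediate
11 | 2-chloro-4-hydroxybenzaldehyde | O=Cc1ccc(O)cc1Cl | starting material
12 | 2-chloro-4-(methoxymethoxy)benzaldehyde | COCOc1ccc(C=O)c(Cl)c1 | intermediate
13 | [2-chloro-4-(methoxymethoxy)phenyl]methanol | COCOc1ccc(CO)c(Cl)c1 | intermediate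
14 | 1-(bromomethyl)-2-chloro-4-(methoxymethoxy)benzene | COCOc1ccc(CBr)c(Cl)c1 | intermediate
15 | vinylboronic acid pinacol ester (2-ethenyl-4,4,5,5-tetramethyl-1,3,2-dioxaborolane) | C=CB1OC(C)(C)C(C)(C)O1 | starting material
16 | [8-(methoxymethoxy)-2,2-dimethyl-7-(3-methylbut-2-en-1-yl)-2H-chromen-6-yl]lithium | CC(C)=CCc1c([Li])cc2c(c1OCOC)OC(C)(C)C=C2 | intermediate (not isolated)
17 | lithium ethenyl[8-(methoxymethoxy)-2,2-dimethyl-7-(3-methylbut-2-en-1-yl)-2H-chromen-6-yl](pinacolato)borate | [Li+].CC(C)=CCc1c([B-]3(C=C)OC(C)(C)C(C)(C)O3)cc2c(c1OCOC)OC(C)(C)C=C2 | intermediate (not isolated)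
18 | 2-[(1R)-3-[2-chloro-4-(methoxymethoxy)phenyl]-1-[8-(methoxymethoxy)-2,2-dimethyl-7-(3-methylbut-2-en-1-yl)-2H-chromen-6-yl]propyl]-4,4,5,5-tetramethyl-1,3,2-dioxaborolane | CC(C)=CCc1c([C@H](B3OC(C)(C)C(C)(C)O3)CCc3ccc(OCOC)cc3Cl)cc2c(c1OCOC)OC(C)(C)C=C2 | intermediate
19 | (1R)-3-[2-chloro-4-(methoxymethoxy)phenyl]-1-[8-(methoxymethoxy)-2,2-dimethyl-7-(3-methylbut-2-en-1-yl)-2H-chromen-6-yl]propan-1-ol | CC(C)=CCc1c([C@H](O)CCc3ccc(OCOC)cc3Cl)cc2c(c1OCOC)OC(C)(C)C=C2 | intermediate
20 | (2R)-7-(methoxymethoxy)-2-[8-(methoxymethoxy)-2,2-dimethyl-7-(3-methylbut-2-en-1-yl)-2H-chromen-6-yl]-3,4-dihydro-2H-chromene | CC(C)=CCc1c([C@H]2CCc3ccc(OCOC)cc3O2)cc2c(c1OCOC)OC(C)(C)C=C2 | intermediate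
21 | (2R)-2-[8-hydroxy-2,2-dimethyl-7-(3-methylbut-2-en-1-yl)-2H-chromen-6-yl]-3,4-dihydro-2H-chromen-7-ol | CC(C)=CCc1c([C@H]2CCc3ccc(O)cc3O2)cc2c(c1O)OC(C)(C)C=C2 | target

## Step count and risks

Total: 14 steps. Longest linear sequence: 10 steps (steps 1, 2, 3, 5, 6, 7, 11, 12, 13, 14). Step 4 and steps 8–10 are side branches.

**Step 11 (key step, proposed new method).**
- What may go wrong: the activated para-alkoxybenzyl bromide may alkylate the ate complex without the metal, or benzyl radicals may escape from nickel, and either would give racemic material. The benzyl halide may homocouple on nickel. The ortho prenyl group may slow the aryl shift. The aryllithium may be quenched by proton transfer from the doubly activated prenyl CH2 if it is allowed to warm before boron is added. The alkylnickel may undergo β-hydride elimination to an alkenylboronate.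
- Fallback (known chemistry): it sets out from 10 and 14 and returns at 19, so step 12 is not needed. Aryllithium 16, made from 10 as in step 11, is acylated with N-methoxy-N-methylacetamide (THF, −78 °C) to give the methyl ketone 1-[8-(methoxymethoxy)-2,2-dimethyl-7-(3-methylbut-2-en-1-yl)-2H-chromen-6-yl]ethan-1-one F1. Its lithium enolate (lithium diisopropylamide, THF, −78 °C) is alkylated with 14 to give 3-[2-chloro-4-(methoxymethoxy)phenyl]-1-[8-(methoxymethoxy)-2,2-dimethyl-7-(3-methylbut-2-en-1-yl)-2H-chromen-6-yl]propan-1-one F2. Noyori asymmetric transfer hydrogenation with RuCl[(R,R)-TsDPEN](p-cymene) in HCO2H/Et3N should then give the R alcohol 19, by analogy with simple aryl alkyl ketones; it leaves the alkenes and the aryl chloride alone. Steps 13 and 14 follow unchanged.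

**Step 13 (palladium-catalysed ring closure).**
- What may go wrong: the palladium alkoxide of a benzylic secondary alcohol may undergo β-hydride elimination, giving a ketone and loss of chlorine. Insertion into the electron-rich aryl chloride may be slow.
- Fallback: it sets out from 19 and returns at 20 and uses no transition metal. Treating 19 with lithium 2,2,6,6-tetramethylpiperidide (3 equiv, THF, −78 → 0 °C) forms the alkoxide and removes the hydrogen at C8, which lies between chlorine and the acetal oxygen. Loss of lithium chloride gives the lithium alkoxide of the 8,8a-aryne F3. The alkoxide adds to C8a, which is both the six-membered ring mode and the aryne carbon meta to the ether oxygen, and protonation on work-up gives 20 with C2 untouched.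

**Step 5 (O-allylation with the aryl bromide present).**
- What may go wrong: zerovalent palladium may insert into the aryl C–Br bond, or the ether may equilibrate to the linear prenyl ether, which would rearrange in step 6 to the wrong (1,1-dimethylallyl) C7 substituent.
- Fallback: it sets out from 5 and returns at 8. Phenol 5 is alkylated with 2 (CuCl2·2H2O, DBU, MeCN, 0 °C) to give 6-bromo-2,2-dimethyl-8-[(2-methylbut-3-yn-2-yl)oxy]-2H-chromene F4. Semi-hydrogenation of the alkyne (H2, Pd/CaCO3 poisoned with Pb(OAc)2, quinoline, EtOAc, rt) gives 8.

**Step 14 (removal of the acetals).**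
- What may go wrong: acid may close the prenyl group onto the freed 8-hydroxyl, add methanol to ring D, or ionise C2–O1 with loss of configuration.
- Fallback: it sets out from 20 and returns at 21 and avoids protic acid. Et3SiOTf and 2,2'-bipyridyl (MeCN, 0 °C → rt) convert the aryl acetals directly into the silyl ethers, giving (2R)-7-(triethylsilyloxy)-2-[2,2-dimethyl-7-(3-methylbut-2-en-1-yl)-8-(triethylsilyloxy)-2H-chromen-6-yl]-3,4-dihydro-2H-chromene F5. Bu4NF buffered with AcOH (THF, 0 °C) then gives 21.

## Further compounds

F1 | step 11 | 1-[8-(methoxymethoxy)-2,2-dimethyl-7-(3-methylbut-2-en-1-yl)-2H-chromen-6-yl]ethan-1-one | CC(C)=CCc1c(C(C)=O)cc2c(c1OCOC)OC(C)(C)C=C2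
F2 | step 11 | 3-[2-chloro-4-(methoxymethoxy)phenyl]-1-[8-(methoxymethoxy)-2,2-dimethyl-7-(3-methylbut-2-en-1-yl)-2H-chromen-6-yl]propan-1-one | CC(C)=CCc1c(C(=O)CCc3ccc(OCOC)cc3Cl)cc2c(c1OCOC)OC(C)(C)C=C2
F3 | step 13 | lithium (1R)-3-[4-(methoxymethoxy)-2,3-didehydrophenyl]-1-[8-(methoxymethoxy)-2,2-dimethyl-7-(3-methylbut-2-en-1-yl)-2H-chromen-6-yl]propan-1-olate (aryne alkoxide) | [Li+].CC(C)=CCc1c([C@H]([O-])CCC3=CC=C(OCOC)C#C3)cc2c(c1OCOC)OC(C)(C)C=C2
F4 | step 5 | 6-bromo-2,2-dimethyl-8-[(2-methylbut-3-yn-2-yl)oxy]-2H-chromene | C#CC(C)(C)Oc1cc(Br)cc2c1OC(C)(C)C=C2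
F5 | step 14 | (2R)-7-(triethylsilyloxy)-2-[2,2-dimethyl-7-(3-methylbut-2-en-1-yl)-8-(triethylsilyloxy)-2H-chromen-6-yl]-3,4-dihydro-2H-chromene | CC(C)=CCc1c([C@H]2CCc3ccc(O[Si](CC)(CC)CC)cc3O2)cc2c(c1O[Si](CC)(CC)CC)OC(C)(C)C=C2
A1 | alternative 1 | 4-[(2R)-7-(tert-butyldimethylsilyloxy)-3,4-dihydro-2H-chromen-2-yl]-3-(3-methylbut-2-en-1-yl)benzene-1,2-diol | CC(C)=CCc1c([C@H]2CCc3ccc(O[Si](C)(C)C(C)(C)C)cc3O2)ccc(O)c1O
A2 | alternative 1 | racemic 1-[3,4-dihydroxy-2-(3-methylbut-2-en-1-yl)phenyl]-3-[2-hydroxy-4-(tert-butyldimethylsilyloxy)phenyl]propan-1-ol | CC(C)=CCc1c(C(O)CCc2ccc(O[Si](C)(C)C(C)(C)C)cc2O)ccc(O)c1O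
A3 | alternative 2 | (2R)-7-(methoxymethoxy)-2-[8-(methoxymethoxy)-2,2-dimethyl-7-(3-methylbut-2-en-1-yl)-2H-chromen-6-yl]-3,4-dihydro-2H-chromene (identical with 20) | CC(C)=CCc1c([C@H]2CCc3ccc(OCOC)cc3O2)cc2c(c1OCOC)OC(C)(C)C=C2
A4 | alternative 2 | (1R)-3-[2-bromo-4-(methoxymethoxy)phenyl]-1-[8-(methoxymethoxy)-2,2-dimethyl-7-(3-methylbut-2-en-1-yl)-2H-chromen-6-yl]propan-1-ol | CC(C)=CCc1c([C@H](O)CCc3ccc(OCOC)cc3Br)cc2c(c1OCOC)OC(C)(C)C=C2
A5 | alternative 3 | (2R)-7-(tert-butyldimethylsilyloxy)-2-[8-(tert-butyldimethylsilyloxy)-2,2-dimethyl-7-(3-methylbut-2-en-1-yl)-2H-chromen-6-yl]-3,4-dihydro-2H-chromene | CC(C)=CCc1c([C@H]2CCc3ccc(O[Si](C)(C)C(C)(C)C)cc3O2)cc2c(c1O[Si](C)(C)C(C)(C)C)OC(C)(C)C=C2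
A6 | alternative 3 | 5-(tert-butyldimethylsilyloxy)-2-(hydroxymethyl)phenol | CC(C)(C)[Si](C)(C)Oc1ccc(CO)c(O)c1
A7 | alternative 3 | 8-(tert-butyldimethylsilyloxy)-6-ethenyl-2,2-dimethyl-7-(3-methylbut-2-en-1-yl)-2H-chromene | CC(C)=CCc1c(C=C)cc2c(c1O[Si](C)(C)C(C)(C)C)OC(C)(C)C=C2
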